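**Remarks on the chemistry**

- Lignan numbering is used throughout: ring A = 4-hydroxy-3-methoxyphenyl on C7, ring B = 3-hydroxy-4,5-dimethoxyphenyl on C7', bridgeheads C8/C8', methylenes C9/C9'. Ts = 4-methylbenzenesulfonyl ("tosyloxy" = TsO), TIPS = tri(propan-2-yl)silyl.
- Correction: the connectivity and the (7S,8R) trans configuration of the diazo lactone and the bicyclic lactone match the target, but the insertion cannot be counted on to put ring B on the convex face. A dirhodium carbene normally transfers the benzylic hydrogen that leaves the aryl pointing away from the metal, that is, syn to the lactone carbonyl. The bicyclic lactone therefore enters the route as its 7'R epimer 16, and C7' is brought to the target configuration in step 12.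
- Redesign of spectator groups only: an acid that ionises the C7'–O bond would ionise C7–O first if ring A carried an alkyl ether. The ring A phenol is therefore carried as an electron-poor tosylate and the ring B phenol as a TIPS ether. This also avoids a final hydrogenolysis next to two benzylic ethers.
- Assumption: the succinate imide of (4S)-4-benzyl-oxazolidin-2-one reacts with the usual Evans syn sense, as propionate imides do.

## Structural features

The target is a 2,6-diaryl-3,7-dioxabicyclo[3.3.0]octane: two tetrahydrofuran rings cis-fused through the C8–C8' bond, each with one aryl group on the carbon next to oxygen (ring A on C7, ring B on C7'). The four stereocentres C7, C8, C8' and C7' are contiguous, (7S,8R,7'S,8'R), and both aryl groups sit on the convex face, each trans to the methylene on the neighbouring bridgehead. The two aryl groups differ, so there is no C2 axis and the halves must be brought in separately. Both C7–O and C7'–O are benzylic ethers: they ionise in acid (epimerisation, aryltetralin formation), are cleaved by hydrogenolysis and are attacked by benzylic oxidants; the free phenols are oxidation-prone. C7 is the more labile centre because ring A has an unhindered para oxygen, whereas the 4-methoxy group of ring B is twisted by two ortho substituents and donates less. The real difficulty is that the convex arrangement of an aryl group is only slightly favoured in this bicycle, so the benzylic configurations must be set deliberately while C8/C8' are fixed absolutely. The key step uses the fact that, when C9' is a lactone carbonyl, C8' is a carbene site whose 1,5 partner through C8–C9–O is the benzylic C7'–H of a ring B benzyl ether.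

## Logic of the disconnections

**21 from 20.** The aryl O–S bond on ring A and the aryl O–Si bond on ring B are cut. The phenols must stay masked to the end, and these two groups are chosen so that one basic operation frees both and no hydrogenolysis is needed beside two benzylic ethers. No skeletal simplification results. The forward step must cleave at sulfur and silicon without disturbing the benzylic C–O bonds.

**20 from 19.** No skeletal bond is cut; the C7'–O bond is broken and re-formed so that 19 is the C7' epimer of 20. This is placed here because the key step is expected to put ring B on the concave face. It lets the insertion be used whatever its facial outcome. The forward step must ionise C7'–O but not C7–O, which is why ring A is kept electron-poor, and it must reach an equilibrium from which 20 can be separated and 19 recycled.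

**19 from 17.** The O–C9' bond of the ring A tetrahydrofuran is cut, giving a diol with a secondary benzylic hydroxyl at C7 and a primary hydroxyl at C9'. Closing at the primary carbon keeps the C7 configuration untouched. The bicycle becomes a monocycle. The forward step needs sulfonylation of the primary hydroxyl only.

**17 from 16.** C9' is returned to the lactone oxidation level. The carbonyl is what makes C8' a carbene carbon in the key step. The forward reduction must spare the aryl sulfonate and the silyl ether.

**16 from 15.** The C8'–C7' bond is cut, opening the ring B tetrahydrofuran to a benzyl ether and removing two stereocentres. This is the strategic cut, because it turns a bicyclic problem into a monocyclic lactone with a simple ether side chain. The forward step must favour 1,5 C–H insertion over hydride shift, dimerisation and arene addition.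

**15 from 13.** The C8'=N2 unit is removed. The forward step needs activation of the lactone alpha carbon, since a plain lactone does not accept a diazo group directly.

**13 from 9 and 11.** The C7'–O bond of the side-chain ether is cut, separating ring B as an aldehyde. This makes the route convergent. The forward step must be non-basic, because the hydroxymethyl lactone translactonises under base.

**11 from 10.** The O–Si bond is cut; the forward step is a simple phenol silylation.

**9 from 8 and 8 from 7.** C9 is traced back to a carboxyl group and then to the acyl-auxiliary. The forward steps must cleave the exocyclic imide and then reduce the acid in the presence of the lactone.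

**7 from 5 and 2.** The C7–C8 bond and the lactone O–C9' acyl bond are cut. This single operation sets C7 and C8 absolutely and delivers the trans lactone. The forward step needs a syn-selective aldol with full auxiliary control, followed by ring closure onto the ester.

**5 from 3 and 4; 2 from 1.** An N-acyl bond and an O–S bond are cut, leading to commercial materials.

## Other disconnections considered

**Alternative 1:** The cut is C7–C8 and C8'–C7' in one operation. In the forward step the dithiane A3 is lithiated with n-BuLi and adds 1,4 to the chiral butenolide A2 anti to the acetal substituent; the lactone enolate is then trapped by the aldehyde A4 anti to the new C8 substituent, giving A1. In A1 the lactone carbonyl is C9', the acetal carbon is C9 and the C8/C8' substituents are trans, as a C9/C9' lactone requires.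
- In its favour: three components, two C–C bonds and both bridgehead centres in one flask, with absolute configuration from a crystalline acetal auxiliary.
- Better than the chosen plan on C7': both benzylic carbons arrive at the ketone or alcohol level, so both ether rings can later be closed through benzylic cations, which should place each aryl trans to its bridgehead neighbour. The chosen plan expects the wrong C7' epimer from its key step and must correct it.
- Better on step economy: roughly eight or nine operations against thirteen.
- Against it here: the dithiane must be unmasked beside two electron-rich arenes and a free benzylic alcohol, and A1 can undergo retro-aldol cleavage under base. After reduction, four hydroxyl groups must close to the furofuran and not to a 2,5-diaryl tetrahydrofuran. The end is a hydrogenolysis of two benzyl ethers beside two benzylic ethers.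
- Mechanism: polar, cryogenic organolithium chemistry against a neutral catalytic carbene step. The two plans are equal in taking C8/C8' from a recoverable chiral controller.
- Overall it is the shorter and stereochemically more direct route on paper. The chosen plan closes each ring by a separate, regiochemically unambiguous reaction, and its two aryl groups never compete in one cationic cyclisation.

**Alternative 2:** The cut is both benzylic C–O bonds, C7–O(C9') and C7'–O(C9). In the forward step DDQ removes hydride from C7 and then C7' of the dibenzylbutanediol A6, and each cation is captured by the hydroxyl on the far methylene, giving A5.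
- In its favour: both rings and both benzylic centres are made in one operation with no prior functionalisation at C7 or C7'. The two stereocentres of A6 are not benzylic and can be set by alkylation chemistry.
- Equal or better on C7': closure through cations should favour the convex aryl arrangement.
- Better on step economy if A6 is available in about six steps.
- Against it here: ring B is a poorer hydride donor than ring A, so the second oxidation may be slower than over-oxidation of the ring A benzylic ether formed first. The C7 cation can also be captured by the ring B arene in a six-membered Friedel–Crafts closure. A5 is itself a bis-benzylic ether exposed to the oxidant. Benzyl ethers on the phenols bring back a final hydrogenolysis.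
- Mechanism: two successive hydride abstractions with all selectivity coming from the substrate, against an intramolecular, position-specific C–H functionalisation in the chosen plan.

**Alternative 3:** The cut is O–C7 and C7–C8. In the forward step TMSOTf exchanges the C9' hydroxyl of the dihydrofuran A8 into the acetal A9, the resulting oxocarbenium ion at C7 is attacked by the enol ether carbon C8, and methanol caps C9, giving A7.
- In its favour: it is convergent, the ring A aldehyde enters late, and a C–C bond and a ring form together under mild Lewis acid.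
- Better than the chosen plan on C7': the trans C7'/C8' relationship is already present in A8 before the bicycle exists.
- Against it here: A7 carries an extra acetal at C9 and is a mixture there. Its reduction to CH2 with a silane and a Lewis acid must not ionise either benzylic ether, and C7–O with an alkoxy-substituted ring A is the most labile bond in A7. The configuration at C7 depends on how the oxocarbenium ion approaches. Enantioselective access to A8 needs its own asymmetric step.
- Equal to the chosen plan: the asymmetric burden is comparable to the aldol, and the step count is similar at about a dozen.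
- Mechanism: a cationic closure in which the C=O+ unit lies inside the forming ring, against a metal carbene insertion; both are five-membered closures onto an oxygen-activated carbon.

Key step: step 9

## Route

Step 1
Reactants: 1 vanillin (4-hydroxy-3-methoxybenzaldehyde)
Product: 2 4-formyl-2-methoxyphenyl 4-methylbenzenesulfonate
Conditions: TsCl, Et3N, DMAP (cat.), CH2Cl2, 0 °C to rt
Reagents that add atoms: 4-methylbenzenesulfonyl chloride, Cc1ccc(cc1)S(Cl)(=O)=O
Why: Phenol sulfonylation; the tosylate survives every later step and makes ring A a poor cation-stabilising group, which protects C7 in steps 11 and 12.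

Step 2
Reactants: 3 (4S)-4-benzyl-1,3-oxazolidin-2-one; 4 methyl 4-chloro-4-oxobutanoate
Product: 5 methyl 4-[(4S)-4-benzyl-2-oxo-1,3-oxazolidin-3-yl]-4-oxobutanoate
Conditions: n-BuLi, THF, −78 °C; then 4, −78 to 0 °C
Reagents that add atoms: none
Why: N-acylation of the lithiated oxazolidinone by the acid chloride; the ester end is untouched at low temperature.

Step 3
Reactants: 5 methyl 4-[(4S)-4-benzyl-2-oxo-1,3-oxazolidin-3-yl]-4-oxobutanoate; 2 4-formyl-2-methoxyphenyl 4-methylbenzenesulfonate
Product: 7 (4S)-4-benzyl-3-({(2S,3S)-2-[3-methoxy-4-(tosyloxy)phenyl]-5-oxooxolan-3-yl}carbonyl)-1,3-oxazolidin-2-one (trans lactone imide), via open syn-aldol hydroxy ester 6 (not isolated)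
Conditions: Bu2BOTf, iPr2NEt, CH2Cl2, 0 °C; 2, −78 to 0 °C; pH 7 buffer, MeOH, H2O2; then TsOH·H2O (cat.), CH2Cl2, rt
Reagents that add atoms: none
Why: Evans syn aldol: the Z boron enolate of the imide (more acidic than the ester) reacts through a chair Zimmerman–Traxler transition state on the face away from the auxiliary benzyl group, setting C7 (S) and C8; the new hydroxyl then closes onto the methyl ester, and a syn aldol maps onto the trans 4,5-disubstituted lactone.

Step 4
Reactants: 7 trans lactone imide
Product: 8 (2S,3S)-2-[3-methoxy-4-(tosyloxy)phenyl]-5-oxooxolane-3-carboxylic acid (trans paraconic acid)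
Conditions: LiOH, H2O2, THF/H2O, 0 °C; Na2SO3; HCl to pH 2
Reagents that add atoms: hydrogen peroxide, OO
Why: Hydroperoxide attacks the exocyclic imide carbonyl selectively (Evans auxiliary hydrolysis) and acidification re-closes any lactone opened by hydroxide; at 0 °C the aryl sulfonate and the C8 centre should be unaffected.

Step 5
Reactants: 8 trans paraconic acid
Product: 9 (4R,5S)-4-(hydroxymethyl)-5-[3-methoxy-4-(tosyloxy)phenyl]oxolan-2-one
Conditions: BH3·SMe2, THF, 0 °C to rt; MeOH quench, neutral work-up
Reagents that add atoms: none
Why: Borane reduces a carboxylic acid through its acyloxyborane far faster than a lactone, so C9 reaches the alcohol level with the lactone intact; the descriptor at C8 changes to R only through priority rules.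

Step 6
Reactants: 10 3-hydroxy-4,5-dimethoxybenzaldehyde
Product: 11 3,4-dimethoxy-5-{[tri(propan-2-yl)silyl]oxy}benzaldehyde
Conditions: TIPSCl, imidazole, DMF, rt
Reagents that add atoms: chlorotri(propan-2-yl)silane, CC(C)[Si](Cl)(C(C)C)C(C)C
Why: Phenol silylation; a silyl ether keeps ring B electron-rich for the insertion and the epimerisation, and is removed by base in the last step.

Step 7
Reactants: 9 (4R,5S)-4-(hydroxymethyl)-5-[3-methoxy-4-(tosyloxy)phenyl]oxolan-2-one; 11 3,4-dimethoxy-5-{[tri(propan-2-yl)silyl]oxy}benzaldehyde
Product: 13 (4R,5S)-4-{[(3,4-dimethoxy-5-{[tri(propan-2-yl)silyl]oxy}phenyl)methoxy]methyl}-5-[3-methoxy-4-(tosyloxy)phenyl]oxolan-2-one, via trimethylsilyl ether 12 (not isolated)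
Conditions: (Me3Si)2NH, TMSOTf (cat.), CH2Cl2, rt, evaporate; 11, Et3SiH, TMSOTf (10 mol%), CH2Cl2, −78 to −40 °C
Reagents that add atoms: none
Why: Reductive etherification: the silyl ether and the aldehyde give an oxocarbenium ion under TMSOTf catalysis and Et3SiH delivers hydride to it; the conditions are non-basic, so the hydroxymethyl lactone cannot translactonise and no stereocentre is touched.

Step 8
Reactants: 13 ether lactone
Product: 15 (4R,5S)-3-diazo-4-{[(3,4-dimethoxy-5-{[tri(propan-2-yl)silyl]oxy}phenyl)methoxy]methyl}-5-[3-methoxy-4-(tosyloxy)phenyl]oxolan-2-one, via 3-trifluoroacetyl lactone 14 (not isolated)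
Conditions: LiN(SiMe3)2, THF, −78 °C; CF3CO2CH2CF3; aq. HCl; then MsN3, Et3N, H2O, MeCN, rt
Reagents that add atoms: methanesulfonyl azide, CS(=O)(=O)N=[N+]=[N-]
Why: Detrifluoroacetylative diazo transfer (a deacylative Regitz transfer): Claisen acylation of the lactone enolate activates C8', and the sulfonyl azide then transfers N2 with loss of the trifluoroacetyl group as its sulfonamide; the enolate has no beta leaving group, and C7 and C8 are not involved.

Step 9
Reactants: 15 trans diazo lactone
Product: 16 (3S,3aR,6R,6aS)-6-(3,4-dimethoxy-5-{[tri(propan-2-yl)silyl]oxy}phenyl)-3-[3-methoxy-4-(tosyloxy)phenyl]tetrahydro-1H,3H-furo[3,4-c]furan-1-one (7S,8R,7'R,8'S; carbonyl at C9', ring B syn to the carbonyl)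
Conditions: Rh2(OAc)4 (2 mol%), CH2Cl2, 40 °C, slow addition of 15 (final 0.01 M)
Reagents that add atoms: none
Why: Rh2(OAc)4 decomposes 15 with loss of N2 to an electrophilic dirhodium carbene at C8' flanked by the lactone carbonyl, which engages the C7'–H bond of the ring B benzyl ether in a three-centre, hydride-transfer-like transition state so that C8'–C7' forms as the metal leaves. The closest known reaction type is the intramolecular 1,5 C–H insertion of alpha-diazo esters and lactones into ether-activated C–H bonds to give tetrahydrofurans. The one ring closed is the ring B tetrahydrofuran (C8', C8, C9, O, C7'), formed in the 1,5 mode through a five-membered cyclic transition state. C8' is controlled by the tether: C9 sits on one face of the lactone at C8, so the new bond can form only on that face and the ring fusion is cis (8'S). C7' is controlled by the catalyst: the benzylic hydrogen transferred is the one that leaves ring B pointing away from the dirhodium core and its carboxylate ligands, that is, toward the lactone carbonyl, so the aryl is expected on the concave face (7'R); this is opposite to the target and is corrected in step 12, and any 7'S epimer formed alongside reaches 20 directly through steps 10 and 11. The step needs 1,5 insertion to outrun the 1,2-hydride shift from C8 (butenolide), carbene dimerisation and addition to the ring B arene; the C7'–H bond is activated by both the ether oxygen and the para-methoxyaryl group, carboxylate ligands favour insertion over arene addition, and slow addition at high dilution suppresses dimerisation. The aryl sulfonate, the silyl ether and the lactone are inert to the carbene.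

Step 10
Reactants: 16 bicyclic lactone
Product: 17 (S)-[(3R,4R,5R)-5-(3,4-dimethoxy-5-{[tri(propan-2-yl)silyl]oxy}phenyl)-4-(hydroxymethyl)oxolan-3-yl][3-methoxy-4-(tosyloxy)phenyl]methanol
Conditions: LiBH4, THF, 0 °C to rt; aq. NH4Cl
Reagents that add atoms: none
Why: Hydride reduction of the lactone to the 1,4-diol; LiBH4 is chosen over LiAlH4 because it leaves the aryl sulfonate S–O bond and the aryl silyl ether alone, and no stereocentre is affected.

Step 11
Reactants: 17 diol
Product: 19 (1S,3aR,4R,6aR)-4-(3,4-dimethoxy-5-{[tri(propan-2-yl)silyl]oxy}phenyl)-1-[3-methoxy-4-(tosyloxy)phenyl]tetrahydro-1H,3H-furo[3,4-c]furan (7'-epimer of 20), via primary methanesulfonate 18 (not isolated)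
Conditions: MsCl (1.1 equiv), pyridine, CH2Cl2, −10 °C to rt
Reagents that add atoms: none
Why: The primary hydroxyl at C9' is sulfonylated selectively and the C7 hydroxyl displaces the mesylate (Williamson-type 5-exo-tet SN2 at C9'), so C7 keeps its configuration; the electron-poor ring A rules out ionisation at C7, and closing this ring first removes the hydroxyl that could otherwise capture a C7' cation in step 12.

Step 12
Reactants: 19 7'-epi furofuran
Product: 20 (1S,3aR,4S,6aR)-4-(3,4-dimethoxy-5-{[tri(propan-2-yl)silyl]oxy}phenyl)-1-[3-methoxy-4-(tosyloxy)phenyl]tetrahydro-1H,3H-furo[3,4-c]furan (both aryl groups on the convex face)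
Conditions: TfOH (10 mol%), CH2Cl2, 0 °C to rt; Et3N quench; chromatography, recovered 19 resubmitted
Reagents that add atoms: none
Why: Acid-catalysed epimerisation of a furofuran benzylic ether: the C7'–O bond ionises to the ring B benzylic cation and re-closes from either face, so C7' equilibrates while C8 and C8' hold the cis fusion. The C7–O bond should not ionise because ring A carries the tosylate, so only two isomers are in play; 20 is expected to be the more stable of them, though by a small margin, hence separation and recycling.

Step 13
Reactants: 20 protected furofuran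
Product: 21 4-[(1S,3aR,4S,6aR)-4-(3-hydroxy-4,5-dimethoxyphenyl)tetrahydro-1H,3H-furo[3,4-c]furan-1-yl]-2-methoxyphenol (target)
Conditions: KOH, MeOH/THF/H2O (degassed), 60 °C; aq. NH4Cl
Reagents that add atoms: none
Why: Hydroxide attacks sulfur of the aryl sulfonate and silicon of the aryl silyl ether, releasing both phenoxides in one operation; benzylic ethers are stable to base, so no stereocentre is touched.

## Compound list

1 | vanillin (4-hydroxy-3-methoxybenzaldehyde) | COc1cc(C=O)ccc1O | starting material
2 | 4-formyl-2-methoxyphenyl 4-methylbenzenesulfonate | COc1cc(C=O)ccc1OS(=O)(=O)c1ccc(C)cc1 | intermediate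
3 | (4S)-4-benzyl-1,3-oxazolidin-2-one | O=C1OC[C@H](Cc2ccccc2)N1 | starting material
4 | methyl 4-chloro-4-oxobutanoate | COC(=O)CCC(Cl)=O | starting material
5 | methyl 4-[(4S)-4-benzyl-2-oxo-1,3-oxazolidin-3-yl]-4-oxobutanoate | COC(=O)CCC(=O)N1[C@@H](Cc2ccccc2)COC1=O | intermediate
6 | methyl (3S,4S)-3-{[(4S)-4-benzyl-2-oxo-1,3-oxazolidin-3-yl]carbonyl}-4-hydroxy-4-[3-methoxy-4-(tosyloxy)phenyl]butanoate | COc1cc([C@@H](O)[C@H](CC(=O)OC)C(=O)N2[C@@H](Cc3ccccc3)COC2=O)ccc1OS(=O)(=O)c1ccc(C)cc1 | intermediate
7 | (4S)-4-benzyl-3-({(2S,3S)-2-[3-methoxy-4-(tosyloxy)phenyl]-5-oxooxolan-3-yl}carbonyl)-1,3-oxazolidin-2-one | COc1cc([C@H]2OC(=O)C[C@@H]2C(=O)N2[C@@H](Cc3ccccc3)COC2=O)ccc1OS(=O)(=O)c1ccc(C)cc1 | intermediate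
8 | (2S,3S)-2-[3-methoxy-4-(tosyloxy)phenyl]-5-oxooxolane-3-carboxylic acid | COc1cc([C@H]2OC(=O)C[C@@H]2C(O)=O)ccc1OS(=O)(=O)c1ccc(C)cc1 | intermediate
9 | (4R,5S)-4-(hydroxymethyl)-5-[3-methoxy-4-(tosyloxy)phenyl]oxolan-2-one | COc1cc([C@H]2OC(=O)C[C@@H]2CO)ccc1OS(=O)(=O)c1ccc(C)cc1 | intermediate
10 | 3-hydroxy-4,5-dimethoxybenzaldehyde | COc1cc(C=O)cc(O)c1OC | starting material
11 | 3,4-dimethoxy-5-{[tri(propan-2-yl)silyl]oxy}benzaldehyde | COc1cc(C=O)cc(O[Si](C(C)C)(C(C)C)C(C)C)c1OC | intermediate
12 | (4R,5S)-5-[3-methoxy-4-(tosyloxy)phenyl]-4-{[(trimethylsilyl)oxy]methyl}oxolan-2-one | COc1cc([C@H]2OC(=O)C[C@@H]2CO[Si](C)(C)C)ccc1OS(=O)(=O)c1ccc(C)cc1 | intermediate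
13 | (4R,5S)-4-{[(3,4-dimethoxy-5-{[tri(propan-2-yl)silyl]oxy}phenyl)methoxy]methyl}-5-[3-methoxy-4-(tosyloxy)phenyl]oxolan-2-one | COc1cc([C@H]2OC(=O)C[C@@H]2COCc2cc(O[Si](C(C)C)(C(C)C)C(C)C)c(OC)c(OC)c2)ccc1OS(=O)(=O)c1ccc(C)cc1 | intermediate
14 | (4R,5S)-4-{[(3,4-dimethoxy-5-{[tri(propan-2-yl)silyl]oxy}phenyl)methoxy]methyl}-5-[3-methoxy-4-(tosyloxy)phenyl]-3-(trifluoroacetyl)oxolan-2-one (C3 epimers and enol) | COc1cc([C@H]2OC(=O)C(C(=O)C(F)(F)F)[C@@H]2COCc2cc(O[Si](C(C)C)(C(C)C)C(C)C)c(OC)c(OC)c2)ccc1OS(=O)(=O)c1ccc(C)cc1 | intermediate
15 | (4R,5S)-3-diazo-4-{[(3,4-dimethoxy-5-{[tri(propan-2-yl)silyl]oxy}phenyl)methoxy]methyl}-5-[3-methoxy-4-(tosyloxy)phenyl]oxolan-2-one | COc1cc([C@H]2OC(=O)C(=[N+]=[N-])[C@@H]2COCc2cc(O[Si](C(C)C)(C(C)C)C(C)C)c(OC)c(OC)c2)ccc1OS(=O)(=O)c1ccc(C)cc1 | intermediate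
16 | (3S,3aR,6R,6aS)-6-(3,4-dimethoxy-5-{[tri(propan-2-yl)silyl]oxy}phenyl)-3-[3-methoxy-4-(tosyloxy)phenyl]tetrahydro-1H,3H-furo[3,4-c]furan-1-one | COc1cc([C@H]2OC(=O)[C@H]3[C@@H]2CO[C@H]3c2cc(O[Si](C(C)C)(C(C)C)C(C)C)c(OC)c(OC)c2)ccc1OS(=O)(=O)c1ccc(C)cc1 | intermediate
17 | (S)-[(3R,4R,5R)-5-(3,4-dimethoxy-5-{[tri(propan-2-yl)silyl]oxy}phenyl)-4-(hydroxymethyl)oxolan-3-yl][3-methoxy-4-(tosyloxy)phenyl]methanol | COc1cc([C@@H](O)[C@H]2CO[C@@H](c3cc(O[Si](C(C)C)(C(C)C)C(C)C)c(OC)c(OC)c3)[C@H]2CO)ccc1OS(=O)(=O)c1ccc(C)cc1 | intermediate
18 | [(2R,3R,4R)-2-(3,4-dimethoxy-5-{[tri(propan-2-yl)silyl]oxy}phenyl)-4-{(S)-hydroxy[3-methoxy-4-(tosyloxy)phenyl]methyl}oxolan-3-yl]methyl methanesulfonate | COc1cc([C@@H](O)[C@H]2CO[C@@H](c3cc(O[Si](C(C)C)(C(C)C)C(C)C)c(OC)c(OC)c3)[C@H]2COS(C)(=O)=O)ccc1OS(=O)(=O)c1ccc(C)cc1 | intermediate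
19 | (1S,3aR,4R,6aR)-4-(3,4-dimethoxy-5-{[tri(propan-2-yl)silyl]oxy}phenyl)-1-[3-methoxy-4-(tosyloxy)phenyl]tetrahydro-1H,3H-furo[3,4-c]furan | COc1cc([C@H]2OC[C@H]3[C@@H]2CO[C@H]3c2cc(O[Si](C(C)C)(C(C)C)C(C)C)c(OC)c(OC)c2)ccc1OS(=O)(=O)c1ccc(C)cc1 | intermediate
20 | (1S,3aR,4S,6aR)-4-(3,4-dimethoxy-5-{[tri(propan-2-yl)silyl]oxy}phenyl)-1-[3-methoxy-4-(tosyloxy)phenyl]tetrahydro-1H,3H-furo[3,4-c]furan | COc1cc([C@H]2OC[C@H]3[C@@H]2CO[C@@H]3c2cc(O[Si](C(C)C)(C(C)C)C(C)C)c(OC)c(OC)c2)ccc1OS(=O)(=O)c1ccc(C)cc1 | intermediate
21 | 4-[(1S,3aR,4S,6aR)-4-(3-hydroxy-4,5-dimethoxyphenyl)tetrahydro-1H,3H-furo[3,4-c]furan-1-yl]-2-methoxyphenol | COc1cc([C@H]2OC[C@H]3[C@@H]2CO[C@@H]3c2cc(O)c(OC)c(OC)c2)ccc1O | target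

## Step count and risks

Total steps: 13. Longest linear sequence: 11 steps (1, 3, 4, 5, 7, 8, 9, 10, 11, 12, 13; the branch through step 2 is equally long).

**Step 9 (key step).** The most likely failure is the 1,2-hydride shift from C8 to the carbene carbon, which gives a butenolide, together with carbene dimerisation and addition to the ring B arene; a tertiary hydrogen sits next to the carbene and nothing but the activated C7'–H bond holds these paths back. The facial outcome at C7' is not a failure mode here, because step 12 is built for it. Fallback: the same C8'–C7' bond is made by an ionic closure without a diazo compound, setting out from 9 and 11. Aldehyde 11 is converted with trimethyl orthoformate and TsOH into its dimethyl acetal {[5-(dimethoxymethyl)-2,3-dimethoxyphenyl]oxy}tri(propan-2-yl)silane F1. Acid-catalysed exchange with 9 (PPTS, removal of methanol) gives the mixed methyl acetal (4R,5S)-4-({[(3,4-dimethoxy-5-{[tri(propan-2-yl)silyl]oxy}phenyl)(methoxy)methyl]oxy}methyl)-5-[3-methoxy-4-(tosyloxy)phenyl]oxolan-2-one F2. TMSOTf and iPr2NEt in CH2Cl2 then form the lactone silyl ketene acetal and ionise the acetal, and an intramolecular Mukaiyama-type addition of C8' to the C7' oxocarbenium ion closes the ring. The sequence comes back to the route at 16; if the C7' epimer forms instead, steps 10 and 11 take it directly to 20.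

**Step 12.** The equilibrium may favour 20 only slightly, ionisation may be slow because ring B is a modest donor, and the cation may be lost by elimination or by attack on an arene. Fallback: C7' is set under kinetic control, setting out from 19. DDQ in wet CH2Cl2 oxidises only the ring B benzylic ether (ring A is deactivated) and opens it to the hydroxy ketone (3,4-dimethoxy-5-{[tri(propan-2-yl)silyl]oxy}phenyl){(3R,4R,5S)-4-(hydroxymethyl)-5-[3-methoxy-4-(tosyloxy)phenyl]oxolan-3-yl}methanone F3, which is reduced at once with NaBH4 at low temperature to the benzylic alcohol {(3R,4R,5S)-4-(hydroxymethyl)-5-[3-methoxy-4-(tosyloxy)phenyl]oxolan-3-yl}(3,4-dimethoxy-5-{[tri(propan-2-yl)silyl]oxy}phenyl)methanol F4 as a mixture at C7'. Brief treatment with catalytic camphorsulfonic acid at 0 °C closes the ether through the benzylic cation, where the aryl group should take the position trans to C9'. The sequence comes back to the route at 20.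

**Step 7.** The aldehyde may be consumed by self-etherification or over-reduction to the methylarene faster than it couples with the silyl ether, because the ring B oxocarbenium ion is well stabilised. Fallback: the ether is made by alkylation, setting out from 11 and 9. NaBH4 reduces 11 to (3,4-dimethoxy-5-{[tri(propan-2-yl)silyl]oxy}phenyl)methanol F5; trichloroacetonitrile and catalytic DBU give (3,4-dimethoxy-5-{[tri(propan-2-yl)silyl]oxy}phenyl)methyl 2,2,2-trichloroacetimidate F6; and 9 is alkylated by F6 with catalytic TfOH in CH2Cl2 at low temperature. The sequence comes back to the route at 13.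

**Step 4.** Hydroperoxide or hydroxide may attack the aryl sulfonate, or the opened hydroxy acid may epimerise before it re-closes. Fallback: the auxiliary is removed reductively from 7 with NaBH4 in THF/H2O, which reduces the exocyclic imide carbonyl directly to the primary alcohol and leaves the lactone. This makes no new compound (F0), skips 8 and comes back to the route at 9.

**Step 13.** Hot alkali acting on the freshly released para-hydroxybenzylic ether may cause quinone methide formation with loss of configuration at C7, air oxidation of the phenoxides, or incomplete sulfonate hydrolysis. Fallback: the two groups are removed by different mechanisms, setting out from 20. Buffered fluoride (Bu4NF, AcOH, THF) removes the silyl ether to give 4-[(1S,3aR,4S,6aR)-4-(3-hydroxy-4,5-dimethoxyphenyl)tetrahydro-1H,3H-furo[3,4-c]furan-1-yl]-2-methoxyphenyl 4-methylbenzenesulfonate F7, and Mg in MeOH at rt then cleaves the S–O bond reductively. The sequence comes back to the route at 21.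

## Further compounds

F1 | step 9 | {[5-(dimethoxymethyl)-2,3-dimethoxyphenyl]oxy}tri(propan-2-yl)silane | COC(OC)c1cc(OC)c(OC)c(O[Si](C(C)C)(C(C)C)C(C)C)c1
F2 | step 9 | (4R,5S)-4-({[(3,4-dimethoxy-5-{[tri(propan-2-yl)silyl]oxy}phenyl)(methoxy)methyl]oxy}methyl)-5-[3-methoxy-4-(tosyloxy)phenyl]oxolan-2-one (acetal epimers) | COc1cc([C@H]2OC(=O)C[C@@H]2COC(OC)c2cc(O[Si](C(C)C)(C(C)C)C(C)C)c(OC)c(OC)c2)ccc1OS(=O)(=O)c1ccc(C)cc1
F3 | step 12 | (3,4-dimethoxy-5-{[tri(propan-2-yl)silyl]oxy}phenyl){(3R,4R,5S)-4-(hydroxymethyl)-5-[3-methoxy-4-(tosyloxy)phenyl]oxolan-3-yl}methanone | COc1cc([C@H]2OC[C@H](C(=O)c3cc(O[Si](C(C)C)(C(C)C)C(C)C)c(OC)c(OC)c3)[C@@H]2CO)ccc1OS(=O)(=O)c1ccc(C)cc1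
F4 | step 12 | {(3R,4R,5S)-4-(hydroxymethyl)-5-[3-methoxy-4-(tosyloxy)phenyl]oxolan-3-yl}(3,4-dimethoxy-5-{[tri(propan-2-yl)silyl]oxy}phenyl)methanol (C7' epimers) | COc1cc([C@H]2OC[C@H](C(O)c3cc(O[Si](C(C)C)(C(C)C)C(C)C)c(OC)c(OC)c3)[C@@H]2CO)ccc1OS(=O)(=O)c1ccc(C)cc1
F5 | step 7 | (3,4-dimethoxy-5-{[tri(propan-2-yl)silyl]oxy}phenyl)methanol | COc1cc(CO)cc(O[Si](C(C)C)(C(C)C)C(C)C)c1OC
F6 | step 7 | (3,4-dimethoxy-5-{[tri(propan-2-yl)silyl]oxy}phenyl)methyl 2,2,2-trichloroacetimidate | COc1cc(COC(=N)C(Cl)(Cl)Cl)cc(O[Si](C(C)C)(C(C)C)C(C)C)c1OC
F0 | step 4 | none | none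
F7 | step 13 | 4-[(1S,3aR,4S,6aR)-4-(3-hydroxy-4,5-dimethoxyphenyl)tetrahydro-1H,3H-furo[3,4-c]furan-1-yl]-2-methoxyphenyl 4-methylbenzenesulfonate | COc1cc([C@H]2OC[C@H]3[C@@H]2CO[C@@H]3c2cc(O)c(OC)c(OC)c2)ccc1OS(=O)(=O)c1ccc(C)cc1
A1 | alternative 1 | trans,trans-trisubstituted 5-(menthyloxy)oxolan-2-one carrying the 2-[4-(benzyloxy)-3-methoxyphenyl]-1,3-dithian-2-yl group on C8 and the [3-(benzyloxy)-4,5-dimethoxyphenyl](hydroxy)methyl group on C8' (configuration as in the SMILES) | O=C1O[C@@H](O[C@@H]3C[C@H](C)CC[C@H]3C(C)C)[C@H](C3(SCCCS3)c3ccc(OCc4ccccc4)c(OC)c3)[C@H]1[C@H](O)c1cc(OCc2ccccc2)c(OC)c(OC)c1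
A2 | alternative 1 | (5R)-5-{[(1R,2S,5R)-5-methyl-2-(propan-2-yl)cyclohexyl]oxy}furan-2(5H)-one | O=C1O[C@@H](O[C@@H]2C[C@H](C)CC[C@H]2C(C)C)C=C1
A3 | alternative 1 | 2-[4-(benzyloxy)-3-methoxyphenyl]-1,3-dithiane | COc1cc(C2SCCCS2)ccc1OCc1ccccc1
A4 | alternative 1 | 3-(benzyloxy)-4,5-dimethoxybenzaldehyde | COc1cc(C=O)cc(OCc2ccccc2)c1OC
A5 | alternative 2 | (1S,3aR,4S,6aR)-1-[4-(benzyloxy)-3-methoxyphenyl]-4-[3-(benzyloxy)-4,5-dimethoxyphenyl]tetrahydro-1H,3H-furo[3,4-c]furan (O,O'-dibenzyl ether of 21) | COc1cc([C@H]2OC[C@H]3[C@@H]2CO[C@@H]3c2cc(OCc4ccccc4)c(OC)c(OC)c2)ccc1OCc1ccccc1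
A6 | alternative 2 | (2R,3R)-2-{[4-(benzyloxy)-3-methoxyphenyl]methyl}-3-{[3-(benzyloxy)-4,5-dimethoxyphenyl]methyl}butane-1,4-diol | OC[C@H](Cc1ccc(OCc2ccccc2)c(OC)c1)[C@@H](Cc1cc(OC)c(OC)c(OCc2ccccc2)c1)CO
A7 | alternative 3 | dibenzyl-protected furofuran with a methoxy acetal at C9 (mixture at C9; other centres as in the SMILES) | COc1cc([C@H]2OC[C@H]3[C@@H]2C(OC)O[C@@H]3c2cc(OCc4ccccc4)c(OC)c(OC)c2)ccc1OCc1ccccc1
A8 | alternative 3 | {(2S,3R)-2-[3-(benzyloxy)-4,5-dimethoxyphenyl]-2,3-dihydrofuran-3-yl}methanol | OC[C@H]1C=CO[C@@H]1c1cc(OCc2ccccc2)c(OC)c(OC)c1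
A9 | alternative 3 | 1-(benzyloxy)-4-(dimethoxymethyl)-2-methoxybenzene | COC(OC)c1ccc(OCc2ccccc2)c(OC)c1
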